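The 1,2-dioxan-3-ol ring (O1–O2–C3–C4–C5–C6) is the closed form of a γ-hydroperoxy ketone: C3 is a masked carbonyl and C6 a tertiary peroxy carbon. The C4–C5 bond between them is therefore cut into a C4 radical beside the C3 ketone and the CH2 end of a 2-methylalk-1-ene. In one operation a trivalent manganese salt under air joins a 2-methyl β-keto ester, the (4R)-alkene and O2, forming C4–C5, C6–O1 and O2–C3 and closing the ring. The keto ester carries a tert-butyl ester on C4, later lost as CO2, and a silyl-protected 2-hydroxyethyl arm on C3, inert in the radical step and oxidised to the acid only at the end.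

Key step: step 8

Remark: the annulation cannot control C6, and C4 is set against C6 only by a thermodynamic preference, so the annulation product and its successors are carried as mixtures (names and SMILES show the 6S series) up to the diol, where the wanted isomer is assumed to be separable by chromatography.

Step 1
Reactants: 1 (R)-citronellal; 2 6-phenylhex-1-ene
Product: 3 (3R)-3-methyl-11-phenylundec-6-enal (E/Z mixture)
Conditions: second-generation Grubbs catalyst (H2IMes)(PCy3)Cl2Ru=CHPh (3 mol %), 2 (3 equiv), CH2Cl2, 40 °C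
Reagents that add atoms: none
Why: Olefin cross-metathesis: the ruthenium alkylidene exchanges the isopropylidene end of the trisubstituted alkene for the alkylidene of the terminal alkene and volatile isobutene leaves, while the aldehyde and the C3 stereocentre are not touched and the E/Z ratio is irrelevant because the alkene is reduced next.

Step 2
Reactants: 3 (3R)-3-methyl-11-phenylundec-6-enal
Product: 4 (3R)-3-methyl-11-phenylundecanal
Conditions: H2 (1 atm), 10% Pd/C, EtOAc, 23 °C
Reagents that add atoms: none
Why: Heterogeneous catalytic hydrogenation saturates the disubstituted alkene far faster than it attacks the aliphatic aldehyde or the arene at 1 atm, and the stereocentre two carbons away is not involved.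

Step 3
Reactants: 4 (3R)-3-methyl-11-phenylundecanal
Product: 5 (4R)-4-methyl-12-phenyldodecan-2-ol (both C2 epimers)
Conditions: MeMgBr, THF, −78 → 0 °C; then aq. NH4Cl
Reagents that add atoms: methylmagnesium bromide, C[Mg]Br
Why: Grignard addition to the aldehyde gives the secondary alcohol as a mixture at the new carbinol carbon, which is of no consequence because that centre becomes a ketone in step 4.

Step 4
Reactants: 5 (4R)-4-methyl-12-phenyldodecan-2-ol
Product: 6 (4R)-4-methyl-12-phenyldodecan-2-one
Conditions: Dess–Martin periodinane, CH2Cl2, 23 °C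
Reagents that add atoms: none
Why: Dess–Martin oxidation of the secondary alcohol to the methyl ketone under neutral conditions, the C4 stereocentre being β to the carbonyl and therefore not epimerisable.

Step 5
Reactants: 6 (4R)-4-methyl-12-phenyldodecan-2-one
Product: 7 (4R)-2,4-dimethyl-12-phenyldodec-1-ene
Conditions: Ph3PCH3Br, KOtBu, THF, 0 → 23 °C
Reagents that add atoms: methyltriphenylphosphonium bromide, C[P+](c1ccccc1)(c1ccccc1)c1ccccc1.[Br-]
Why: Wittig methylenation with the non-stabilised ylide made in the flask converts the unhindered methyl ketone into the 1,1-disubstituted alkene without touching the β-stereocentre.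

Step 6
Reactants: 8 methyl 3-hydroxypropanoate
Product: 9 methyl 3-[(tert-butyldiphenylsilyl)oxy]propanoate
Conditions: TBDPSCl, imidazole, DMF, 23 °C
Reagents that add atoms: tert-butyl(chloro)diphenylsilane, CC(C)(C)[Si](Cl)(c1ccccc1)c1ccccc1
Why: Imidazole-mediated silylation of the primary alcohol installs a TBDPS ether, chosen because it withstands both AcOH in step 8 and TFA in step 9.

Step 7
Reactants: 10 tert-butyl propanoate; 9 methyl 3-[(tert-butyldiphenylsilyl)oxy]propanoate
Product: 12 tert-butyl 5-[(tert-butyldiphenylsilyl)oxy]-2-methyl-3-oxopentanoate, via lithium enolate 11 (not isolated)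
Conditions: 10 (2.2 equiv), LiN(iPr)2 (2.2 equiv), THF, −78 °C; then 9 (1 equiv), −78 → −30 °C; then AcOH
Reagents that add atoms: none
Why: Crossed Claisen condensation: the lithium enolate of the tert-butyl ester, which does not self-condense at −78 °C, acylates at the methyl ester and a second equivalent of enolate deprotonates the β-keto ester as it forms, which prevents further addition; C2 is formed racemic and becomes a radical centre in step 8.

Step 8
Reactants: 7 (4R)-2,4-dimethyl-12-phenyldodec-1-ene; 12 tert-butyl 5-[(tert-butyldiphenylsilyl)oxy]-2-methyl-3-oxopentanoate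
Product: 14 tert-butyl (6S)-3-{2-[(tert-butyldiphenylsilyl)oxy]ethyl}-3-hydroxy-4,6-dimethyl-6-[(2R)-2-methyl-10-phenyldecyl]-1,2-dioxane-4-carboxylate, via open-chain hydroperoxide 13 (not isolated)
Conditions: 7 (1 equiv), 12 (2 equiv), Mn(OAc)3·2H2O (0.2 equiv), AcOH, dry air (1 atm), 23 °C
Reagents that add atoms: dioxygen, O=O
Why: Trivalent manganese oxidises the enol of 12 at C2, its only 1,3-dicarbonyl C–H, to an electrophilic tertiary radical that adds to the unsubstituted terminus of the electron-rich alkene 7 (new C4–C5 bond); the tertiary C6 radical captures O2 (C6–O1), divalent manganese reduces the peroxyl radical and so returns the trivalent salt, and hydroperoxide 13 adds to the C3 ketone (O2–C3). The closest known reaction type is the manganese triacetate and O2 peroxycyclisation of 1,3-dicarbonyl compounds with 1,1-disubstituted alkenes to 1,2-dioxan-3-ols. The dioxane ring closes by 6-exo-trig hemiketalisation of the hydroperoxide onto the ketone. C6 is set when the planar radical meets O2, with no useful bias from C2', so both C6 epimers should form in comparable amounts; C4 (radical addition) and C3 (reversible hemiketal closure) are formed without control and are reset in step 9. The step needs regioselective attack at the CH2 terminus, secured by radical polarity and by formation of the tertiary radical, and a single oxidisable site, secured by the silyl ether arm, which unlike an ester or an aldehyde equivalent offers no second dicarbonyl position. Air in place of pure O2 and an excess of 12 should keep direct oxygenation of the keto ester radical behind its addition to the alkene.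

Step 9
Reactants: 14 tert-butyl (6S)-3-{2-[(tert-butyldiphenylsilyl)oxy]ethyl}-3-hydroxy-4,6-dimethyl-6-[(2R)-2-methyl-10-phenyldecyl]-1,2-dioxane-4-carboxylate
Product: 16 (3S,4R,6S)-3-{2-[(tert-butyldiphenylsilyl)oxy]ethyl}-4,6-dimethyl-6-[(2R)-2-methyl-10-phenyldecyl]-1,2-dioxan-3-ol, via carboxylic acid 15 (not isolated)
Conditions: TFA/CH2Cl2 (1:4), 0 → 23 °C; concentrate; CHCl3, 40 °C
Reagents that add atoms: none
Why: Acidolysis of the tert-butyl ester (loss of isobutene) frees acid 15, whose ring-open β-keto acid tautomer decarboxylates, and reversible ring opening with acid-catalysed enolisation then equilibrates C4 and C3 so that the 4-methyl group sits equatorial and the anomerically favoured axial 3-hydroxyl cis to it (with the bulkier C6 chain equatorial in the wanted isomer, a preference expected to be modest), the primary TBDPS ether being kept on purpose so that no free hydroxyl can lactonise onto the C4 acid.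

Step 10
Reactants: 16 (3S,4R,6S)-3-{2-[(tert-butyldiphenylsilyl)oxy]ethyl}-4,6-dimethyl-6-[(2R)-2-methyl-10-phenyldecyl]-1,2-dioxan-3-ol
Product: 17 (3S,4R,6S)-3-(2-hydroxyethyl)-4,6-dimethyl-6-[(2R)-2-methyl-10-phenyldecyl]-1,2-dioxan-3-ol
Conditions: HF·pyridine, pyridine, THF, 0 → 23 °C; chromatography (separation of diastereomers)
Reagents that add atoms: none
Why: Fluoride-driven cleavage of the silyl ether (strong Si–F bond) under buffered, non-basic conditions leaves the peroxide and the hemiketal intact, and the free diol is the stage at which the (3S,4R,6S) isomer is separated by chromatography from the 6R series and from its C4 epimer, the latter being returned to acid equilibration.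

Step 11
Reactants: 17 (3S,4R,6S)-3-(2-hydroxyethyl)-4,6-dimethyl-6-[(2R)-2-methyl-10-phenyldecyl]-1,2-dioxan-3-ol
Product: 19 2-[(3S,4R,6S)-3-hydroxy-4,6-dimethyl-6-[(2R)-2-methyl-10-phenyldecyl]-1,2-dioxan-3-yl]acetic acid, via aldehyde 18 (not isolated)
Conditions: TEMPO (0.2 equiv), PhI(OAc)2 (2.2 equiv), MeCN/H2O (1:1), 0 → 23 °C
Reagents that add atoms: water, O
Why: Oxoammonium-catalysed oxidation (TEMPO with PhI(OAc)2 as terminal oxidant) takes the primary alcohol through aldehyde 18 and its hydrate to the acid at near-neutral pH, where the tertiary hemiketal hydroxyl cannot be oxidised, the dialkyl peroxide is inert and no base is present that could act on the ring-open β-keto acid form.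

Compound list
1 | (R)-citronellal, (3R)-3,7-dimethyloct-6-enal | C[C@H](CCC=C(C)C)CC=O | starting material
2 | 6-phenylhex-1-ene | C=CCCCCc1ccccc1 | starting material
3 | (3R)-3-methyl-11-phenylundec-6-enal (E/Z mixture) | C[C@H](CCC=CCCCCc1ccccc1)CC=O | intermediate
4 | (3R)-3-methyl-11-phenylundecanal | C[C@H](CCCCCCCCc1ccccc1)CC=O | intermediate
5 | (4R)-4-methyl-12-phenyldodecan-2-ol (both C2 epimers) | C[C@H](CCCCCCCCc1ccccc1)CC(C)O | intermediate
6 | (4R)-4-methyl-12-phenyldodecan-2-one | C[C@H](CCCCCCCCc1ccccc1)CC(C)=O | intermediate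
7 | (4R)-2,4-dimethyl-12-phenyldodec-1-ene | C[C@H](CCCCCCCCc1ccccc1)CC(C)=C | intermediate
8 | methyl 3-hydroxypropanoate | COC(=O)CCO | starting material
9 | methyl 3-[(tert-butyldiphenylsilyl)oxy]propanoate | COC(=O)CCO[Si](c1ccccc1)(c1ccccc1)C(C)(C)C | intermediate
10 | tert-butyl propanoate | CCC(=O)OC(C)(C)C | starting material
11 | lithium enolate of tert-butyl propanoate (lithium 1-tert-butoxyprop-1-en-1-olate) | [Li+].CC=C([O-])OC(C)(C)C | intermediate (not isolated)
12 | tert-butyl 5-[(tert-butyldiphenylsilyl)oxy]-2-methyl-3-oxopentanoate (racemic at C2) | CC(C(=O)CCO[Si](c1ccccc1)(c1ccccc1)C(C)(C)C)C(=O)OC(C)(C)C | intermediate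
13 | tert-butyl 5-[(tert-butyldiphenylsilyl)oxy]-2-[(2S,4R)-2-hydroperoxy-2,4-dimethyl-12-phenyldodecyl]-2-methyl-3-oxopentanoate (formed with the 2R epimer; ester-bearing carbon unassigned) | C[C@H](CCCCCCCCc1ccccc1)C[C@](C)(OO)CC(C)(C(=O)OC(C)(C)C)C(=O)CCO[Si](c1ccccc1)(c1ccccc1)C(C)(C)C | intermediate (not isolated)
14 | tert-butyl (6S)-3-{2-[(tert-butyldiphenylsilyl)oxy]ethyl}-3-hydroxy-4,6-dimethyl-6-[(2R)-2-methyl-10-phenyldecyl]-1,2-dioxane-4-carboxylate (formed with the 6R epimer; C3 and C4 unassigned) | C[C@H](CCCCCCCCc1ccccc1)C[C@@]1(C)CC(C)(C(=O)OC(C)(C)C)C(O)(CCO[Si](c2ccccc2)(c2ccccc2)C(C)(C)C)OO1 | intermediate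
15 | (6S)-3-{2-[(tert-butyldiphenylsilyl)oxy]ethyl}-3-hydroxy-4,6-dimethyl-6-[(2R)-2-methyl-10-phenyldecyl]-1,2-dioxane-4-carboxylic acid (with the 6R epimer; C3 and C4 unassigned) | C[C@H](CCCCCCCCc1ccccc1)C[C@@]1(C)CC(C)(C(=O)O)C(O)(CCO[Si](c2ccccc2)(c2ccccc2)C(C)(C)C)OO1 | intermediate (not isolated)
16 | (3S,4R,6S)-3-{2-[(tert-butyldiphenylsilyl)oxy]ethyl}-4,6-dimethyl-6-[(2R)-2-methyl-10-phenyldecyl]-1,2-dioxan-3-ol (carried with its diastereomers) | C[C@H](CCCCCCCCc1ccccc1)C[C@@]1(C)C[C@@H](C)[C@](O)(CCO[Si](c2ccccc2)(c2ccccc2)C(C)(C)C)OO1 | intermediate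
17 | (3S,4R,6S)-3-(2-hydroxyethyl)-4,6-dimethyl-6-[(2R)-2-methyl-10-phenyldecyl]-1,2-dioxan-3-ol | C[C@H](CCCCCCCCc1ccccc1)C[C@@]1(C)C[C@@H](C)[C@](O)(CCO)OO1 | intermediate
18 | 2-[(3S,4R,6S)-3-hydroxy-4,6-dimethyl-6-[(2R)-2-methyl-10-phenyldecyl]-1,2-dioxan-3-yl]acetaldehyde | C[C@H](CCCCCCCCc1ccccc1)C[C@@]1(C)C[C@@H](C)[C@](O)(CC=O)OO1 | intermediate (not isolated)
19 | 2-[(3S,4R,6S)-3-hydroxy-4,6-dimethyl-6-[(2R)-2-methyl-10-phenyldecyl]-1,2-dioxan-3-yl]acetic acid | C[C@H](CCCCCCCCc1ccccc1)C[C@@]1(C)C[C@@H](C)[C@](O)(CC(=O)O)OO1 | target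

Total step count: 11
Longest linear sequence: 9 steps (steps 1–5 and 8–11, from (R)-citronellal); the keto ester branch is steps 6–7.

Steps most likely to fail

Step 8. The keto ester radical may be captured by O2 (oxygenation and cleavage of the keto ester) faster than it adds to the unactivated dialkyl alkene, so that little annulation takes place. The fallback separates carbon–carbon bond formation from oxygenation and sets out from 12 and 7. Anaerobic oxidative allylation with Mn(OAc)3·2H2O and Cu(OAc)2·H2O in AcOH at 60 °C under N2, in which divalent copper oxidises the adduct radical to the alkene, should give tert-butyl 5-[(tert-butyldiphenylsilyl)oxy]-2-methyl-2-[(4R)-4-methyl-2-methylidene-12-phenyldodecyl]-3-oxopentanoate F1, together with double-bond isomers that converge in the next operation. Cobalt-catalysed hydroperoxysilylation (Isayama–Mukaiyama reaction: Co(acac)2, O2, Et3SiH, ClCH2CH2Cl, 23 °C) should then place the peroxide on the tertiary carbon and give tert-butyl 5-[(tert-butyldiphenylsilyl)oxy]-2-{(2S,4R)-2,4-dimethyl-12-phenyl-2-[(triethylsilyl)peroxy]dodecyl}-2-methyl-3-oxopentanoate F2 with its 2R epimer. Mild aqueous acid (AcOH/THF/H2O, 23 °C) removes the triethylsilyl group from the peroxide, the hydroperoxide closes onto the ketone, and the route is rejoined at 14.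

Step 9. The ring-closed form of acid 15 is a β-hydroxy acid, so decarboxylation may stall. Prolonged strong acid also invites heterolysis of the O–O bond (Criegee-type rearrangement of the peroxy hemiketal) or early loss of the silyl ether followed by lactonisation. The fallback exchanges the acid-labile ester for one that fluoride cleaves and sets out from 12. Transesterification through the acylketene (2-(trimethylsilyl)ethanol, toluene, 110 °C, tert-butanol distilled off) should give 2-(trimethylsilyl)ethyl 5-[(tert-butyldiphenylsilyl)oxy]-2-methyl-3-oxopentanoate F3. Annulation of F3 with 7 under the conditions of step 8 should give 2-(trimethylsilyl)ethyl (6S)-3-{2-[(tert-butyldiphenylsilyl)oxy]ethyl}-3-hydroxy-4,6-dimethyl-6-[(2R)-2-methyl-10-phenyldecyl]-1,2-dioxane-4-carboxylate F4 with its 6R epimer. Bu4NF buffered with AcOH in THF at 23 °C then fragments the ester, removes the TBDPS group and lets the β-keto carboxylate lose CO2 without strong acid. A brief treatment with pyridinium p-toluenesulfonate in wet CH2Cl2 equilibrates C3 and C4, and the route is rejoined at 17.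

Step 11. At the aldehyde stage the hemiketal may open to an enolised β-keto aldehyde or lose water towards the arm, and the ring-open β-keto acid form of the product may decarboxylate if the oxidation is slow. The fallback locks C3 before the oxidation and sets out from 17. Methanol with catalytic pyridinium p-toluenesulfonate at 23 °C should convert the hemiketal into the methyl peroxyketal 2-[(3S,4R,6S)-3-methoxy-4,6-dimethyl-6-[(2R)-2-methyl-10-phenyldecyl]-1,2-dioxan-3-yl]ethan-1-ol F5, which cannot open. The same TEMPO/PhI(OAc)2 oxidation should give 2-[(3S,4R,6S)-3-methoxy-4,6-dimethyl-6-[(2R)-2-methyl-10-phenyldecyl]-1,2-dioxan-3-yl]acetic acid F6. Hydrolysis of the ketal with TFA/H2O/THF at 0 °C returns the hemiketal, and the route ends at 19.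

Further compounds
F1 | step 8 | tert-butyl 5-[(tert-butyldiphenylsilyl)oxy]-2-methyl-2-[(4R)-4-methyl-2-methylidene-12-phenyldodecyl]-3-oxopentanoate | C[C@H](CCCCCCCCc1ccccc1)CC(=C)CC(C)(C(=O)OC(C)(C)C)C(=O)CCO[Si](c1ccccc1)(c1ccccc1)C(C)(C)C
F2 | step 8 | tert-butyl 5-[(tert-butyldiphenylsilyl)oxy]-2-{(2S,4R)-2,4-dimethyl-12-phenyl-2-[(triethylsilyl)peroxy]dodecyl}-2-methyl-3-oxopentanoate | C[C@H](CCCCCCCCc1ccccc1)C[C@](C)(OO[Si](CC)(CC)CC)CC(C)(C(=O)OC(C)(C)C)C(=O)CCO[Si](c1ccccc1)(c1ccccc1)C(C)(C)C
F3 | step 9 | 2-(trimethylsilyl)ethyl 5-[(tert-butyldiphenylsilyl)oxy]-2-methyl-3-oxopentanoate | CC(C(=O)CCO[Si](c1ccccc1)(c1ccccc1)C(C)(C)C)C(=O)OCC[Si](C)(C)C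
F4 | step 9 | 2-(trimethylsilyl)ethyl (6S)-3-{2-[(tert-butyldiphenylsilyl)oxy]ethyl}-3-hydroxy-4,6-dimethyl-6-[(2R)-2-methyl-10-phenyldecyl]-1,2-dioxane-4-carboxylate | C[C@H](CCCCCCCCc1ccccc1)C[C@@]1(C)CC(C)(C(=O)OCC[Si](C)(C)C)C(O)(CCO[Si](c2ccccc2)(c2ccccc2)C(C)(C)C)OO1
F5 | step 11 | 2-[(3S,4R,6S)-3-methoxy-4,6-dimethyl-6-[(2R)-2-methyl-10-phenyldecyl]-1,2-dioxan-3-yl]ethan-1-ol | C[C@H](CCCCCCCCc1ccccc1)C[C@@]1(C)C[C@@H](C)[C@](OC)(CCO)OO1
F6 | step 11 | 2-[(3S,4R,6S)-3-methoxy-4,6-dimethyl-6-[(2R)-2-methyl-10-phenyldecyl]-1,2-dioxan-3-yl]acetic acid | C[C@H](CCCCCCCCc1ccccc1)C[C@@]1(C)C[C@@H](C)[C@](OC)(CC(=O)O)OO1
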